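The vessel is stirred and held at constant volume and temperature, and J enters either at once or in portions.

| setting | teal | green | Saturday's | Thursday's |
|---|---|---|---|---|
| E | 1 M | 1.8 M | 1.2 M | 0.80 M |
| J | 1 equiv (in portions, 2) | 1 equiv (in portions, 2) | 1.00 equiv (in portions, 2) | 1.00 equiv |
| remark | run made earlier; portions every 20 min | run made earlier; portions every 20 min | the portions of J follow each other after 20 min, the first at the start | everything together at the start |
| time |  |  | 40 min | 60 min |

| run | time / min | L / % | E / % |
|---|---|---|---|
| teal | 1.50 | 20.1 | 12.0 |
| teal | 3.00 | 26.7 | 3.7 |
| teal | 6.00 | 29.6 | 0.6 |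
| teal | 10.0 | 28.4 | 0 |
| teal | 20.0 | 30.0 | 1.0 |
| green | 2.00 | 22.4 | 7.3 |
| green | 5.00 | 27.9 | 0.7 |
| green | 10.0 | 28.4 | 0 |
| green | 15.0 | 29.0 | 0 |
| green | 20.0 | 29.7 | 0 |

(scatter of a reading: 0.5 percentage points)

- a species is counted by the E in it: one Q counts as two
- what may be going on: E <-> J; E -> L; J -> X; J <-> D; D -> Z; E + L -> Q; J -> G
- in a conversion J counts as not yet reacted; D counts as reacted
- where the amount of E changes, what is given in equivalents or mol% on it follows

* which one finishes higher in amount of L, in percent of the E and J together charged ("neither" within 2 percentage points) (Saturday's / Thursday's / neither)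
* amount of L at the end, in percent of the E and J together charged, Saturday's
* amount of L at the end, in percent of the E and J together charged, Thursday's

Teal and green differ in c_E, yet at 10.0 min both read 28.4% of L as percent of charge, so I take the steps as first order. Amounts then add: the final L is a times E's share of the charge plus b times J's share, however J enters. Here a is the L that one unit of E ends as, and b the same for J.

In teal and green, up to the second portion, E is half of the whole charge and J a quarter, and the last readings of L average 29.8%. J reaches L through E, so b lies between nil and a. Saturday's and Thursday's each charge equal E and J, so on this reckoning each ends between 29.8% and 39.8%.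

To tighten this, I replace J by its mean over teal's first two equal stretches, which takes J's return to E as equal in both. Subtracting the stretches gives a reading of 2.20 units of E leaving per unit of L, and the size of the mean cancels; the error lies in J's unread curve and in the scatter. The averaged L then gives an estimated return chance from J to E of 0.258, so I estimate a as 0.529 and b as 0.136, the yield of L per unit of J. I commit to 33.3% for both flasks, hence neither.

The forecast gives 32% for Saturday's and 35.5% for Thursday's, inside my bracket, and picks Thursday's: “Thursday's is probably higher, but this is uncertain.”

The flask gives 34.4% for Saturday's and 34.9% for Thursday's, so neither.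

    E ⇌ J (K = 1.90, k = 0.0130 /s)
    E → L (k = 0.00900 /s)
    J → X (k = 0.0110 /s)
    J ⇌ D (K = 0.0920, k = 0.00190 /s)
    D → Z (k = 0.00670 /s)
    E + L → Q (k = 6.60 × 10⁻⁴ /M/s)
    J → G (k = 4.00 × 10⁻⁷ /s)

In Saturday's, the second portion meets 0% of E and L goes from 29.9% to 34.4% by the end, which is 0.180 per unit of J in that portion against my 0.136. In Saturday's, the main reason for J's low yield of L is the step from J to X: struck out, L reaches 76.8%. For Thursday's neighbour with 0.400 equiv of J, a and b give 41.7%, and that flask stands at 42.0%.

The runs are calculated from invented constants; scatter was added.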